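**Retrosynthetic overview**
- The target comes from its bis-benzyl ether TBDPS-protected precursor: the aryl ketone is a late oxidation of a benzylic carbinol, and both phenols travel as benzyl ethers.
- The oxolane ring is closed from a triol by O-alkylation at a primary tosylate, so no stereocentre is touched; the triol comes from LiAlH4 opening of an α-(hydroxybenzyl)-γ-butyrolactone.
- Key C–C bond: intermolecular aldol between the lithium enolate of the (4R,5S)-γ-aryl-β-(silyloxymethyl)butyrolactone and O-benzylisovanillin, which sets the third ring stereocentre anti to its neighbour.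
- The lactone comes from an Evans syn-aldol of (S)-4-benzyl-3-pentenoyloxazolidinone with the same aldehyde (sets the other two stereocentres), then auxiliary reduction, silylation, alkene cleavage and lactol oxidation.
- Ring order: temporary γ-lactone (steps 6–7), opened in step 9, then the oxolane of the target (step 10). Both aryl units derive from isovanillin.

Assumption: the carbinol carbon made in step 8 is carried as an epimer mixture because it becomes the ketone carbon in step 11; it, the lactol carbon of 14 and the diol carbon of 12 carry no stereodescriptor in the SMILES.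

**Route**

Step 1
Reactants: 1 isovanillin
Product: 2 3-(benzyloxy)-4-methoxybenzaldehyde
Conditions: BnBr, K2CO3, DMF, rt
Reagents that add atoms: benzyl bromide, BrCc1ccccc1
Why: Williamson ether synthesis on the phenoxide protects the phenol as a benzyl ether that survives every later basic, hydridic and oxidative step.

Step 2
Reactants: 3 (S)-4-benzyl-1,3-oxazolidin-2-one; 4 pent-4-enoyl chloride
Product: 6 (S)-4-benzyl-3-(pent-4-enoyl)-1,3-oxazolidin-2-one, via lithium oxazolidinide 5 (not isolated)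
Conditions: n-BuLi, THF, −78 °C; then 4, −78 → 0 °C
Reagents that add atoms: none
Why: N-acylation (nucleophilic acyl substitution) of the lithiated auxiliary by the acid chloride is a standard, clean imide synthesis.

Step 3
Reactants: 6 (S)-4-benzyl-3-(pent-4-enoyl)-1,3-oxazolidin-2-one; 2 3-(benzyloxy)-4-methoxybenzaldehyde
Product: 9 (S)-4-benzyl-3-{(2S)-2-[(S)-[3-(benzyloxy)-4-methoxyphenyl](hydroxy)methyl]pent-4-enoyl}-1,3-oxazolidin-2-one, via boron enolate 7 (not isolated), via boron aldolate 8 (not isolated)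
Conditions: Bu2BOTf, i-Pr2NEt, CH2Cl2, 0 °C; 2, −78 → 0 °C; then pH 7 buffer, MeOH, 30% H2O2, 0 °C
Reagents that add atoms: none
Why: Evans syn-aldol reaction: the Z-boron enolate reacts through a Zimmerman–Traxler chair on the face opposite the (S)-benzyl group, giving the (2S,3S) syn adduct that becomes C5 (S) and C4 (R) of the target oxolane.

Step 4
Reactants: 9 Evans aldol adduct
Product: 10 (1S,2R)-1-[3-(benzyloxy)-4-methoxyphenyl]-2-(prop-2-en-1-yl)propane-1,3-diol
Conditions: LiBH4, H2O (1 equiv), Et2O, 0 °C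
Reagents that add atoms: none
Why: Reductive cleavage of the imide by LiBH4 attacks only the exocyclic carbonyl, releasing the auxiliary and the primary alcohol without touching either stereocentre.

Step 5
Reactants: 10 the 1,3-diol
Product: 11 (1S,2R)-1-[3-(benzyloxy)-4-methoxyphenyl]-2-{[(tert-butyldiphenylsilyl)oxy]methyl}pent-4-en-1-ol
Conditions: TBDPSCl, imidazole, CH2Cl2, 0 °C
Reagents that add atoms: tert-butyl(chloro)diphenylsilane (TBDPSCl), CC(C)(C)[Si](Cl)(c1ccccc1)c1ccccc1
Why: Sterically controlled silylation takes the primary hydroxyl and leaves the hindered secondary benzylic one free for lactol formation.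

Step 6
Reactants: 11 the homoallylic alcohol
Product: 14 (4R,5S)-5-[3-(benzyloxy)-4-methoxyphenyl]-4-{[(tert-butyldiphenylsilyl)oxy]methyl}oxolan-2-ol (anomer mixture), via vicinal diol 12 (not isolated), via hydroxy aldehyde 13 (not isolated)
Conditions: OsO4 (2 mol %), NaIO4, 2,6-lutidine, dioxane–H2O 3:1, rt
Reagents that add atoms: osmium tetroxide, O=[Os](=O)(=O)=O (catalytic O-transfer agent); sodium periodate, [Na+].[O-]I(=O)(=O)=O (terminal oxidant that supplies the oxygen)
Why: Lemieux–Johnson oxidative cleavage of the terminal alkene gives a γ-hydroxy aldehyde that closes spontaneously to the five-membered lactol, and it spares the electron-rich arenes that ozone could attack.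

Step 7
Reactants: 14 the lactol
Product: 15 (4R,5S)-5-[3-(benzyloxy)-4-methoxyphenyl]-4-{[(tert-butyldiphenylsilyl)oxy]methyl}oxolan-2-one
Conditions: TPAP (5 mol %), NMO, 4 Å MS, CH2Cl2, rt
Reagents that add atoms: none
Why: Ley–Griffith oxidation converts the lactol to the trans-4,5-disubstituted γ-lactone under neutral conditions that leave the silyl and benzyl ethers and the benzylic C–O stereocentre alone.

Step 8
Reactants: 15 the lactone; 2 3-(benzyloxy)-4-methoxybenzaldehyde
Product: 18 (3R,4R,5S)-5-[3-(benzyloxy)-4-methoxyphenyl]-3-{[3-(benzyloxy)-4-methoxyphenyl](hydroxy)methyl}-4-{[(tert-butyldiphenylsilyl)oxy]methyl}oxolan-2-one (carbinol epimers), via lithium enolate 16 (not isolated), via lithium aldolate 17 (not isolated)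
Conditions: LDA, THF, −78 °C; 2, −78 °C; AcOH quench at −78 °C
Reagents that add atoms: none
Why: Intermolecular aldol addition of the lactone lithium enolate: the aldehyde approaches anti to the adjacent C4 CH2OTBDPS group, giving the 3,4-trans product (3R), while the uncontrolled carbinol centre is removed later by oxidation.

Step 9
Reactants: 18 the aldol lactone
Product: 19 (1S,2R,3S)-1-[3-(benzyloxy)-4-methoxyphenyl]-3-{[3-(benzyloxy)-4-methoxyphenyl](hydroxy)methyl}-2-{[(tert-butyldiphenylsilyl)oxy]methyl}butane-1,4-diol (carbinol epimers)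
Conditions: LiAlH4, THF, 0 °C; Fieser work-up
Reagents that add atoms: none
Why: Hydride reduction of the lactone to the diol is faster than retro-aldol at 0 °C and exposes the single primary hydroxyl needed for ring closure; the basic work-up avoids ionising the benzylic alcohols.

Step 10
Reactants: 19 the triol
Product: 21 [3-(benzyloxy)-4-methoxyphenyl][(3S,4R,5S)-5-[3-(benzyloxy)-4-methoxyphenyl]-4-{[(tert-butyldiphenylsilyl)oxy]methyl}oxolan-3-yl]methanol (carbinol epimers), via primary tosylate 20 (not isolated)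
Conditions: TsCl (1.1 equiv), pyridine, 0 °C → rt, then 60 °C
Reagents that add atoms: none
Why: Selective sulfonylation of the only primary hydroxyl, then intramolecular Williamson etherification (5-exo-tet) by the C1 benzylic hydroxyl, far faster than the 4-exo alternative from the other carbinol; substitution occurs at CH2, so all three stereocentres are retained.

Step 11
Reactants: 21 the oxolanyl carbinol
Product: 22 [3-(benzyloxy)-4-methoxyphenyl][(3S,4R,5S)-5-[3-(benzyloxy)-4-methoxyphenyl]-4-{[(tert-butyldiphenylsilyl)oxy]methyl}oxolan-3-yl]methanone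
Conditions: Dess–Martin periodinane, CH2Cl2, rt
Reagents that add atoms: none
Why: Dess–Martin oxidation converges both carbinol epimers to the aryl ketone, and the adjacent stereocentre already has the thermodynamically preferred all-trans arrangement, so enolisation cannot erode it.

Step 12
Reactants: 22 the silyl ether ketone
Product: 23 [3-(benzyloxy)-4-methoxyphenyl][(3S,4R,5S)-5-[3-(benzyloxy)-4-methoxyphenyl]-4-(hydroxymethyl)oxolan-3-yl]methanone
Conditions: HF·pyridine, THF–pyridine, 0 °C → rt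
Reagents that add atoms: none
Why: Fluoride-mediated Si–O cleavage under buffered, non-basic conditions frees the primary alcohol without triggering retro-oxa-Michael opening of the β-alkoxy ketone.

Step 13
Reactants: 23 the bis-benzyl ether
Product: 24 (3-hydroxy-4-methoxyphenyl)[(3S,4R,5S)-4-(hydroxymethyl)-5-(3-hydroxy-4-methoxyphenyl)oxolan-3-yl]methanone
Conditions: H2 (1 atm), 10% Pd/C, EtOAc, rt, stopped at full debenzylation
Reagents that add atoms: none
Why: Catalytic hydrogenolysis cleaves aryl benzyl ethers much faster than it reduces a p-methoxy-deactivated aryl ketone or the dialkyl benzylic ether of the ring in neutral EtOAc.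

**Compound list**

1 | isovanillin (3-hydroxy-4-methoxybenzaldehyde) | COc1ccc(C=O)cc1O | starting material
2 | 3-(benzyloxy)-4-methoxybenzaldehyde | COc1ccc(C=O)cc1OCc1ccccc1 | intermediate
3 | (S)-4-benzyl-1,3-oxazolidin-2-one | O=C1N[C@@H](Cc2ccccc2)CO1 | starting material
4 | pent-4-enoyl chloride | C=CCCC(Cl)=O | starting material
5 | lithium (S)-4-benzyl-2-oxo-1,3-oxazolidin-3-ide | [Li+].O=C1[N-][C@@H](Cc2ccccc2)CO1 | intermediate
6 | (S)-4-benzyl-3-(pent-4-enoyl)-1,3-oxazolidin-2-one | C=CCCC(=O)N1C(=O)OC[C@@H]1Cc1ccccc1 | intermediate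
7 | (Z)-dibutylboron enolate of 6 (allyl CH2 cis to OBBu2) | C=CC/C=C(\OB(CCCC)CCCC)N1C(=O)OC[C@@H]1Cc1ccccc1 | intermediate
8 | O-dibutylboryl aldolate of 9 | O=C1OC[C@H](Cc2ccccc2)N1C(=O)[C@@H](CC=C)[C@H](OB(CCCC)CCCC)c1ccc(OC)c(OCc2ccccc2)c1 | intermediate
9 | (S)-4-benzyl-3-{(2S)-2-[(S)-[3-(benzyloxy)-4-methoxyphenyl](hydroxy)methyl]pent-4-enoyl}-1,3-oxazolidin-2-one | O=C1OC[C@H](Cc2ccccc2)N1C(=O)[C@@H](CC=C)[C@H](O)c1ccc(OC)c(OCc2ccccc2)c1 | intermediate
10 | (1S,2R)-1-[3-(benzyloxy)-4-methoxyphenyl]-2-(prop-2-en-1-yl)propane-1,3-diol | OC[C@@H](CC=C)[C@H](O)c1ccc(OC)c(OCc2ccccc2)c1 | intermediate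
11 | (1S,2R)-1-[3-(benzyloxy)-4-methoxyphenyl]-2-{[(tert-butyldiphenylsilyl)oxy]methyl}pent-4-en-1-ol | CC(C)(C)[Si](c1ccccc1)(c1ccccc1)OC[C@@H](CC=C)[C@H](O)c1ccc(OC)c(OCc2ccccc2)c1 | intermediate
12 | (4R,5S)-5-[3-(benzyloxy)-4-methoxyphenyl]-4-{[(tert-butyldiphenylsilyl)oxy]methyl}pentane-1,2,5-triol (C2 epimers) | CC(C)(C)[Si](c1ccccc1)(c1ccccc1)OC[C@@H](CC(O)CO)[C@H](O)c1ccc(OC)c(OCc2ccccc2)c1 | intermediate
13 | (3R,4S)-4-[3-(benzyloxy)-4-methoxyphenyl]-3-{[(tert-butyldiphenylsilyl)oxy]methyl}-4-hydroxybutanal | CC(C)(C)[Si](c1ccccc1)(c1ccccc1)OC[C@@H](CC=O)[C@H](O)c1ccc(OC)c(OCc2ccccc2)c1 | intermediate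
14 | (4R,5S)-5-[3-(benzyloxy)-4-methoxyphenyl]-4-{[(tert-butyldiphenylsilyl)oxy]methyl}oxolan-2-ol (anomers) | OC1C[C@H](CO[Si](c2ccccc2)(c2ccccc2)C(C)(C)C)[C@@H](c2ccc(OC)c(OCc3ccccc3)c2)O1 | intermediate
15 | (4R,5S)-5-[3-(benzyloxy)-4-methoxyphenyl]-4-{[(tert-butyldiphenylsilyl)oxy]methyl}oxolan-2-one | O=C1C[C@H](CO[Si](c2ccccc2)(c2ccccc2)C(C)(C)C)[C@@H](c2ccc(OC)c(OCc3ccccc3)c2)O1 | intermediate
16 | lithium enolate of 15 | [Li+].[O-]C1=C[C@H](CO[Si](c2ccccc2)(c2ccccc2)C(C)(C)C)[C@@H](c2ccc(OC)c(OCc3ccccc3)c2)O1 | intermediate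
17 | lithium aldolate of 18 | O=C1[C@@H](C([O-])c2ccc(OC)c(OCc3ccccc3)c2)[C@H](CO[Si](c2ccccc2)(c2ccccc2)C(C)(C)C)[C@@H](c2ccc(OC)c(OCc3ccccc3)c2)O1.[Li+] | intermediate
18 | (3R,4R,5S)-5-[3-(benzyloxy)-4-methoxyphenyl]-3-{[3-(benzyloxy)-4-methoxyphenyl](hydroxy)methyl}-4-{[(tert-butyldiphenylsilyl)oxy]methyl}oxolan-2-one (carbinol epimers) | O=C1[C@@H](C(O)c2ccc(OC)c(OCc3ccccc3)c2)[C@H](CO[Si](c2ccccc2)(c2ccccc2)C(C)(C)C)[C@@H](c2ccc(OC)c(OCc3ccccc3)c2)O1 | intermediate
19 | (1S,2R,3S)-1-[3-(benzyloxy)-4-methoxyphenyl]-3-{[3-(benzyloxy)-4-methoxyphenyl](hydroxy)methyl}-2-{[(tert-butyldiphenylsilyl)oxy]methyl}butane-1,4-diol (carbinol epimers) | OC[C@@H](C(O)c1ccc(OC)c(OCc2ccccc2)c1)[C@H](CO[Si](c1ccccc1)(c1ccccc1)C(C)(C)C)[C@H](O)c1ccc(OC)c(OCc2ccccc2)c1 | intermediate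
20 | primary 4-methylbenzenesulfonate of 19 (tosyl on the CH2OH oxygen) | Cc1ccc(cc1)S(=O)(=O)OC[C@@H](C(O)c1ccc(OC)c(OCc2ccccc2)c1)[C@H](CO[Si](c1ccccc1)(c1ccccc1)C(C)(C)C)[C@H](O)c1ccc(OC)c(OCc2ccccc2)c1 | intermediate
21 | [3-(benzyloxy)-4-methoxyphenyl][(3S,4R,5S)-5-[3-(benzyloxy)-4-methoxyphenyl]-4-{[(tert-butyldiphenylsilyl)oxy]methyl}oxolan-3-yl]methanol (carbinol epimers; ring all-trans) | OC(c1ccc(OC)c(OCc2ccccc2)c1)[C@@H]1CO[C@H](c2ccc(OC)c(OCc3ccccc3)c2)[C@H]1CO[Si](c1ccccc1)(c1ccccc1)C(C)(C)C | intermediate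
22 | [3-(benzyloxy)-4-methoxyphenyl][(3S,4R,5S)-5-[3-(benzyloxy)-4-methoxyphenyl]-4-{[(tert-butyldiphenylsilyl)oxy]methyl}oxolan-3-yl]methanone | O=C(c1ccc(OC)c(OCc2ccccc2)c1)[C@@H]1CO[C@H](c2ccc(OC)c(OCc3ccccc3)c2)[C@H]1CO[Si](c1ccccc1)(c1ccccc1)C(C)(C)C | intermediate
23 | [3-(benzyloxy)-4-methoxyphenyl][(3S,4R,5S)-5-[3-(benzyloxy)-4-methoxyphenyl]-4-(hydroxymethyl)oxolan-3-yl]methanone | O=C(c1ccc(OC)c(OCc2ccccc2)c1)[C@@H]1CO[C@H](c2ccc(OC)c(OCc3ccccc3)c2)[C@H]1CO | intermediate
24 | (3-hydroxy-4-methoxyphenyl)[(3S,4R,5S)-4-(hydroxymethyl)-5-(3-hydroxy-4-methoxyphenyl)oxolan-3-yl]methanone (CNP0234761.1) | COc1ccc(C(=O)[C@@H]2CO[C@H](c3ccc(OC)c(O)c3)[C@H]2CO)cc1O | target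

**Totals**

Total step count: 13. Longest linear sequence: 12 steps (3 → 24 through steps 2–13; the branch from 1 through steps 1 and 3–13 is equally long).

**Three steps most likely to fail, each with a fallback**

Step 8 (lactone aldol). The lithium aldolate of an electron-rich benzaldehyde can revert (retro-aldol) or the enolate can be sluggish. The fallback sets out from 15: LDA then TMSCl (THF, −78 °C) gives the trimethylsilyl ketene acetal F1. A Mukaiyama aldol addition of F1 to 2 (BF3·OEt2, CH2Cl2, −78 °C) proceeds through an open transition state with no basic aldolate, again anti to the C4 substituent, and after aqueous work-up comes back to the route at 18. Any minor C3 epimer carried forward is corrected at the ketone stage, where the all-trans isomer is the thermodynamic one.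

Step 10 (tosylation and ring closure with a free second carbinol). The risk is sulfonylation or ionisation at a benzylic hydroxyl, or participation of the wrong oxygen. The fallback sets out from 18 and caps the aldol hydroxyl first: TBSOTf and 2,6-lutidine give the TBS ether F2, and LiAlH4 at −20 °C gives the diol F3. TsCl in pyridine followed by NaH in THF then closes the only ring that can form, giving the bis-silyl oxolane F4. TBAF removes both silyl groups to give the diol F5, and activated MnO2 in CH2Cl2 oxidises only the benzylic alcohol, which comes back to the route at 23.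

Step 13 (hydrogenolysis). The risk is over-reduction of the aryl ketone or hydrogenolytic opening of the 2-aryl oxolane. The fallback sets out from 23 and avoids reduction altogether: BCl3 with pentamethylbenzene as benzyl-cation scavenger (CH2Cl2, −78 °C, MeOH quench) cleaves only the aryl benzyl ethers and arrives directly at 24; no new compound is formed (F0).

**Further compounds**

F1 | step 8 | tert-butyl{[(2S,3R)-2-[3-(benzyloxy)-4-methoxyphenyl]-5-[(trimethylsilyl)oxy]-2,3-dihydrofuran-3-yl]methoxy}diphenylsilane | C[Si](C)(C)OC1=C[C@H](CO[Si](c2ccccc2)(c2ccccc2)C(C)(C)C)[C@@H](c2ccc(OC)c(OCc3ccccc3)c2)O1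
F2 | step 10 | O-TBS ether of 18 at the carbinol: (3R,4R,5S)-5-[3-(benzyloxy)-4-methoxyphenyl]-3-{[3-(benzyloxy)-4-methoxyphenyl][(tert-butyldimethylsilyl)oxy]methyl}-4-{[(tert-butyldiphenylsilyl)oxy]methyl}oxolan-2-one | O=C1[C@@H](C(O[Si](C)(C)C(C)(C)C)c2ccc(OC)c(OCc3ccccc3)c2)[C@H](CO[Si](c2ccccc2)(c2ccccc2)C(C)(C)C)[C@@H](c2ccc(OC)c(OCc3ccccc3)c2)O1
F3 | step 10 | (1S,2R,3S)-1-[3-(benzyloxy)-4-methoxyphenyl]-3-{[3-(benzyloxy)-4-methoxyphenyl][(tert-butyldimethylsilyl)oxy]methyl}-2-{[(tert-butyldiphenylsilyl)oxy]methyl}butane-1,4-diol | OC[C@@H](C(O[Si](C)(C)C(C)(C)C)c1ccc(OC)c(OCc2ccccc2)c1)[C@H](CO[Si](c1ccccc1)(c1ccccc1)C(C)(C)C)[C@H](O)c1ccc(OC)c(OCc2ccccc2)c1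
F4 | step 10 | O-TBS ether of 21: (2S,3R,4S)-2-[3-(benzyloxy)-4-methoxyphenyl]-4-{[3-(benzyloxy)-4-methoxyphenyl][(tert-butyldimethylsilyl)oxy]methyl}-3-{[(tert-butyldiphenylsilyl)oxy]methyl}oxolane | CC(C)(C)[Si](C)(C)OC(c1ccc(OC)c(OCc2ccccc2)c1)[C@@H]1CO[C@H](c2ccc(OC)c(OCc3ccccc3)c2)[C@H]1CO[Si](c1ccccc1)(c1ccccc1)C(C)(C)C
F5 | step 10 | [3-(benzyloxy)-4-methoxyphenyl][(3S,4R,5S)-5-[3-(benzyloxy)-4-methoxyphenyl]-4-(hydroxymethyl)oxolan-3-yl]methanol (carbinol epimers) | OC(c1ccc(OC)c(OCc2ccccc2)c1)[C@@H]1CO[C@H](c2ccc(OC)c(OCc3ccccc3)c2)[C@H]1CO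
F0 | step 13 | none | none
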